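## Analysis of the target

The target is galangin (3,5,7-trihydroxy-2-phenylchromen-4-one; rings A, C and B) that carries a seven-carbon chain at C8 of ring A. Numbered from its phenyl end, the chain has C1–C2 as a phenethyl unit, C3 as a ketone, C5 as the methine bonded to flavonol C8, and C6–C7 leading to the guaiacyl ring D (4-hydroxy-3-methoxyphenyl). Chain C5 is the only stereocentre and is R (ring A > C4 > C6 > H). Nothing else in the molecule can relay or correct it, so a catalyst or reagent has to set it. C5 is benzylic to a ring carbon flanked by two oxygenated carbons (C7 and C8a), so every bond made to it is made at a di-ortho-substituted centre. The sensitive parts are the very electron-rich phloroglucinol-type ring A, the flavonol enol-ketone, four phenolic hydroxyls beside a methyl ether that must stay, and the C3 ketone, which can close onto a free C7 hydroxyl as a cyclic ketal under acid. The synthesis is hard for two reasons: absolute control at the hindered C5, and regiochemistry on ring A, where ring C must be annulated through the oxygen ortho to the chain and the ring carbon next to it, so the three ring A oxygens have to be told apart. The strategy rests on C5 lying beta to the C3 carbonyl and being bonded to a ring A carbon that can begin as an aldehyde carbon. C5 is then the beta carbon of an (E)-aryl enone, which a small boryl nucleophile can reach, and the resulting C5–B bond can be exchanged for C5–C6 with retention.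

## Retrosynthetic reasoning

**26 from 25.** The last disconnection removes the four benzyl groups (O3, O5 and O7 of the flavonol, O4 of ring D). Benzyl is kept from the first step to the last because it leaves by neutral hydrogenolysis, which spares the hydroxy ketone. The C3 ketone is already free in 25: it is unmasked while O7 is still an ether and cannot add to it.

**25 from 23 through 24.** Ring C is cut at O1–C2 and C2–C3. Forward, a Baker–Venkataraman shift moves the benzoyl group of 23 from the ring A oxygen to the alpha carbon of the aryl ketone, giving 24. Acid then closes O1–C2 with loss of water and hydrolyses the dioxolane in the same operation. The C3 oxygen is carried in as a benzyl ether, so the electron-rich flavone never has to be oxidised, and the oxidative chalcone closure, which drifts towards aurones when an alkoxy group sits next to the carbonyl, is avoided. The dioxolane must still be present here, because a free C3 ketone would give a second enolate that competes for the benzoate.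

**23 from 21 and 22; 21 from 18 and 19.** These cut the ester and then the C4–C4a bond. Ring A of 18 has two unsubstituted carbons, and only the one between the free hydroxyl and the benzyloxy group leads to the 8-alkyl flavonol. The selectivity is taken from the oxygen itself: magnesium phenolate 20 binds acyl chloride 19 and delivers it to the ortho carbon through a chelate. A Lewis-acid Fries rearrangement of the corresponding ester would make the same bond, but three benzyl ethers and a dioxolane would not survive the Lewis acids it needs.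

**18 from 17.** Only the ring A oxygen that becomes O1 is freed. Its protecting group must leave without acid, because the dioxolane has to stay until ring C is closed. It must also be small, because it sits ortho to the carbon at which the stereocentre is made. A 2-(trimethylsilyl)ethoxymethyl (SEM) ether meets both: it is no larger near the ring than a methoxymethyl ether and is cleaved by a fluoride source. An acid-labile acetal could not be removed beside the dioxolane.

**17 from 16.** The C6=C7 double bond is saturated directly after it is made, by a metal-free transfer of H2. While the alkene is present C5 is allylic as well as benzylic. A strong base could then shift the double bond into C5. Palladium hydride could do the same during the final hydrogenolysis. A free ortho phenol could add across the alkene under acid to give a flavan. Removing the alkene first takes all three risks out of the later steps.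

**16 from 8 and 12.** The C5–C6 bond is cut. Forward, bromide 12 is converted into alkenyllithium 13, which adds to the boron of 8 to give complex 14. A 1,2-shift of the benzylic carbon from boron to carbon (through 15) followed by anti elimination is the Zweifel olefination. The migrating carbon keeps its configuration, so the centre set at boron is the centre of the target. The alkene geometry is irrelevant because the alkene is reduced next.

**12 from 11; 11 from 9 and 10.** The ring D partner comes from the catalogue aldehyde 9 (the benzyl ether of vanillin) by condensation with 10 and bromodecarboxylation.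

**8 from 7.** The C3 ketone is masked as a dioxolane. It must not meet 13, and it must not enolise in the Baker–Venkataraman step.

**7 from 5 and 6.** The C5–B bond is cut, which is the key disconnection. A chiral copper boryl adds to the (E)-enone 5 and puts boron on the beta carbon. Boron is chosen over a carbon nucleophile because the group bonding to the crowded C5 is the small boryl unit, while the ligated copper goes to the unhindered C4.

**5 from 3 and 4.** The C4=C5 double bond is cut. A Horner–Wadsworth–Emmons reaction with the catalogue beta-keto phosphonate 4 is used in place of an aldol condensation of the methyl ketone. It can only react at the phosphonate carbon and gives the E isomer.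

**3 from 2; 2 from 1.** The ring A oxygens are differentiated on the aldehyde. The para hydroxyl and one ortho hydroxyl of 1 are benzylated, the remaining ortho hydroxyl is held back by its hydrogen bond to the aldehyde, and it then receives the SEM group.

## Alternatives that were turned down

**Alternative 1:** Ring A is built last, by cutting the flavonol C8–C8a and C6–C7 bonds. Forward, 3-(benzyloxy)cyclobut-2-en-1-one A2 is heated with the siloxyalkyne A3, which already carries C5 with its two arms. A2 opens to a vinylketene, adds to the alkyne in a [2+2] sense, and the four-membered ring reopens and closes by a six-electron electrocyclisation to phenol A1.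
- For: the three ring A oxygens come out differentiated by construction, with the free hydroxyl exactly where ring C needs it. No bond is ever made to C5 at a crowded arene, because the arene grows around it. On ring A regiochemistry this route is stronger than the chosen one, which needs steps 1, 2 and 10 to do the same job.
- Against: the stereochemical problem is only moved. A3 needs C5 set at a propargylic carbon by separate asymmetric chemistry and then a sensitive silyl ynol ether built on it, which costs many steps. The thermal benzannulation must place a branched substituent between two oxygens. A2 must be prepared.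
- Comparison: the chosen route sets C5 catalytically in one step on an enone that is three steps from catalogue compounds.

**Alternative 2:** C5 is made the ring carbon of the prochiral cyclobutanone A5. A chiral Brønsted acid with aqueous peroxide inserts oxygen into one of the two enantiotopic carbonyl–CH2 bonds and gives lactone A4.
- For: it is metal-free, and the reagent acts at a carbonyl two bonds from the arene, so the ortho substituents do not block it. That is a real advantage over the chosen key step, where the reagent must reach C5 itself. The two arms of C5 emerge differentiated.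
- Against: peroxide and acid meet a phloroglucinol-type ring and an acid-labile acetal. A5 needs a ketene cycloaddition to the styrene and a dehalogenation. After the key step the one-carbon CH2–O arm has to become C6 and gain C7 and ring D. That passes through the aldehyde oxidation level directly beside the benzylic C5, where epimerisation is easy, while the acyl arm still has to be converted into the C3 ketone.
- Comparison: the chosen route makes the centre later, forms the C5–C6 bond stereospecifically from boron, and never places a carbonyl next to C5.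

**Alternative 3:** The C5–H bond is cut. The 4-alkylcoumarin A7 is reduced by a copper hydride carrying a bulky chiral bis-phosphine to the dihydrocoumarin A6.
- For: hydride is even smaller than boryl. The ring locks the alkene geometry. Both arms of C5 are in place before the centre is set, so no boron-to-carbon exchange and no alkene reduction follow. Opening the lactone frees exactly the phenol that ring C needs. A7 is available by a Pechmann condensation. On step economy this route is as strong as the chosen one or stronger.
- Against: the acceptor is beta,beta-disubstituted with a peri benzyloxy group beside the reacting carbon. The catalyst must distinguish a fused aryl from a 2-arylethyl chain at a fully substituted carbon. Turning the lactone into the C3 ketone liberates the ortho phenol and the ketone together, and they close to a cyclic ketal unless further protection steps are added.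
- Comparison: the chosen route forms the centre on a disubstituted (E)-enone of a well-studied class, keeps the ketone at its final oxidation level from step 3, and introduces ring D late from the boronate, so the ring D unit can be varied without repeating the asymmetric step.

Key step: step 4

Assumption: the (S,R_P) antipode of the ferrocenyl diphosphine is taken to deliver boron to the enone face that gives (R)-7; if the sense of induction on this substrate is the opposite, the equally available (R,S_P) antipode is used and nothing else changes.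

Assumption: the target is addressed in the open hydroxy-ketone form that is drawn; a cyclic hemiketal between the C7 hydroxyl and the C3 ketone, if present at equilibrium, is the same compound.

Abbreviations in the step lines: ArA = 2,4-bis(benzyloxy)-6-{[2-(trimethylsilyl)ethoxy]methoxy}phenyl; ArD = 4-(benzyloxy)-3-methoxyphenyl; Bpin = 4,4,5,5-tetramethyl-1,3,2-dioxaborolan-2-yl; SEM = [2-(trimethylsilyl)ethoxy]methyl; Bn = benzyl.

## Route

Step 1
Reactants: 1 2,4,6-trihydroxybenzaldehyde
Product: 2 2,4-bis(benzyloxy)-6-hydroxybenzaldehyde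
Conditions: BnBr (2.1 equiv), K2CO3, DMF, 0 °C → rt
Reagents that add atoms: benzyl bromide, BrCc1ccccc1
Why: Williamson etherification; the para hydroxyl and one ortho hydroxyl are alkylated, while the second ortho hydroxyl stays hydrogen-bonded to the aldehyde and is much less nucleophilic, so alkylation should stop at the bis-ether.

Step 2
Reactants: 2 2,4-bis(benzyloxy)-6-hydroxybenzaldehyde
Product: 3 2,4-bis(benzyloxy)-6-{[2-(trimethylsilyl)ethoxy]methoxy}benzaldehyde
Conditions: NaH, DMF, 0 °C; SEMCl, 0 °C → rt
Reagents that add atoms: 2-(trimethylsilyl)ethoxymethyl chloride, C[Si](C)(C)CCOCCl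
Why: Irreversible deprotonation of the chelated phenol and alkylation with the chloromethyl ether (acetal-type protection); SEM is small next to the future stereocentre and is later removed by fluoride, not acid.

Step 3
Reactants: 3 2,4-bis(benzyloxy)-6-{[2-(trimethylsilyl)ethoxy]methoxy}benzaldehyde; 4 dimethyl (2-oxo-4-phenylbutyl)phosphonate
Product: 5 (1E)-1-ArA-5-phenylpent-1-en-3-one
Conditions: NaH, THF, 0 °C → 60 °C
Reagents that add atoms: none
Why: Horner–Wadsworth–Emmons olefination with the stabilised beta-keto phosphonate anion should give the (E)-enone only, and it fixes the site of C–C bond formation, which an aldol condensation of the methyl ketone would leave open.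

Step 4
Reactants: 5 (1E)-1-ArA-5-phenylpent-1-en-3-one; 6 bis(pinacolato)diboron
Product: 7 (1R)-1-ArA-5-phenyl-1-Bpin-pentan-3-one
Conditions: CuCl (5 mol %), NaOtBu (8 mol %), (S)-1-[(R_P)-2-(diphenylphosphino)ferrocenyl]ethyldicyclohexylphosphine (5.5 mol %), MeOH (2 equiv), THF, rt
Reagents that add atoms: none
Why: CuCl and NaOtBu give the ligated copper tert-butoxide, which undergoes sigma-bond metathesis with 6 to the chiral copper boryl; this inserts the C4=C5 bond of 5 in a syn borylcupration that puts boron on the beta carbon C5 and copper on C4 as a copper enolate, and methanol protonates the enolate and returns a copper alkoxide to the cycle. The closest known reaction type is the copper-catalysed enantioselective beta-borylation of acyclic beta-aryl alpha,beta-unsaturated ketones and esters with 6 and an alcohol additive under ferrocenyl diphosphine ligands. No ring is closed. The new stereocentre C5 (R) is set by catalyst control: the chiral diphosphine on copper differentiates the two faces of the enone, and the single E geometry from step 3 ties one face to one enantiomer. The step needs beta regioselectivity and 1,4- over 1,2-addition, both of which follow from the polarisation of the enone and the soft copper boryl. It also needs reactivity at a carbon flanked by two ortho oxygens, and here the substrate helps because the atom that bonds to C5 is the small boron while the phosphine-bearing copper goes to the open C4. The benzyl and SEM ethers offer no reactive site to the copper boryl, and the C–B bond formed is configurationally stable.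

Step 5
Reactants: 7 (1R)-1-ArA-5-phenyl-1-Bpin-pentan-3-one
Product: 8 2-[(2R)-2-ArA-2-Bpin-ethyl]-2-(2-phenylethyl)-1,3-dioxolane
Conditions: (Me3SiOCH2)2, Me3SiOTf (5 mol %), CH2Cl2, −78 → −20 °C; pyridine quench
Reagents that add atoms: 1,2-bis(trimethylsilyloxy)ethane, C[Si](C)(C)OCCO[Si](C)(C)C
Why: Acetalisation with the bis-silyl ether of ethylene glycol under catalytic silyl triflate (Noyori conditions) is aprotic and cold, so the SEM acetal and the pinacol boronate should not exchange; the dioxolane shields C3 from the alkenyllithium of step 8 and from enolisation in step 13.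

Step 6
Reactants: 9 4-(benzyloxy)-3-methoxybenzaldehyde; 10 malonic acid
Product: 11 (2E)-3-[4-(benzyloxy)-3-methoxyphenyl]prop-2-enoic acid
Conditions: pyridine, piperidine (cat.), 95 °C
Reagents that add atoms: none
Why: Knoevenagel–Doebner condensation with decarboxylation should give the (E)-cinnamic acid.

Step 7
Reactants: 11 (2E)-3-[4-(benzyloxy)-3-methoxyphenyl]prop-2-enoic acid
Product: 12 1-(benzyloxy)-4-[(E)-2-bromoethenyl]-2-methoxybenzene
Conditions: N-bromosuccinimide, Et3N (10 mol %), CH2Cl2, rt
Reagents that add atoms: N-bromosuccinimide, O=C1CCC(=O)N1Br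
Why: Base-catalysed bromodecarboxylation (Hunsdiecker type): bromination of the electron-rich cinnamate and loss of CO2 should give the (E)-bromoalkene, a pathway favoured by the para alkoxy group.

Step 8
Reactants: 8 2-[(2R)-2-ArA-2-Bpin-ethyl]-2-(2-phenylethyl)-1,3-dioxolane; 12 1-(benzyloxy)-4-[(E)-2-bromoethenyl]-2-methoxybenzene
Product: 16 2-[(2S,3Z)-2-ArA-4-ArD-but-3-en-1-yl]-2-(2-phenylethyl)-1,3-dioxolane, via alkenyllithium 13 (not isolated), via lithium boronate complex 14 (not isolated), via beta-iodoalkyl boronate 15 (not isolated)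
Conditions: 12 (1.3 equiv), t-BuLi (2.6 equiv), Et2O/THF, −78 °C; 8, THF, −78 °C; I2, MeOH, −78 °C; NaOMe, MeOH, −78 °C → rt
Reagents that add atoms: none
Why: Zweifel olefination: bromine–lithium exchange gives 13 with retention of geometry, and 13 adds to the boron of 8 to form 14. Iodine activates the alkenyl group, the benzylic carbon shifts from boron to the neighbouring carbon with retention of configuration to give 15, and methoxide induces anti elimination of boron and iodine. C5–C6 thus replaces C5–B stereospecifically (the descriptor changes from R to S only because the priorities change); the Z geometry that an (E)-alkenyl partner gives is of no consequence because the alkene is reduced in step 9.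

Step 9
Reactants: 16 2-[(2S,3Z)-2-ArA-4-ArD-but-3-en-1-yl]-2-(2-phenylethyl)-1,3-dioxolane
Product: 17 2-[(2R)-2-ArA-4-ArD-butyl]-2-(2-phenylethyl)-1,3-dioxolane
Conditions: TsNHNH2 (excess), NaOAc, DME/H2O, reflux
Reagents that add atoms: none
Why: Diimide reduction: diimide formed in the flask transfers H2 to the unpolarised C6=C7 bond through a cyclic transition state without metal hydride intermediates, so the double bond cannot migrate into C5 and the stereocentre is untouched; benzyl ethers, the SEM acetal and the dioxolane are inert.

Step 10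
Reactants: 17 2-[(2R)-2-ArA-4-ArD-butyl]-2-(2-phenylethyl)-1,3-dioxolane
Product: 18 3,5-bis(benzyloxy)-2-{(2R)-4-ArD-1-[2-(2-phenylethyl)-1,3-dioxolan-2-yl]butan-2-yl}phenol
Conditions: Bu4NF, ethylenediamine, DMF, 70 °C
Reagents that add atoms: none
Why: Fluoride-induced SEM cleavage: fluoride attacks the remote silicon and the group fragments to fluorotrimethylsilane, ethene and formaldehyde (trapped by the diamine so that it cannot hydroxymethylate the electron-rich phenoxide); the conditions are not acidic, so the dioxolane and the benzyl ethers should stay.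

Step 11
Reactants: 18 3,5-bis(benzyloxy)-2-{(2R)-4-ArD-1-[2-(2-phenylethyl)-1,3-dioxolan-2-yl]butan-2-yl}phenol; 19 (benzyloxy)acetyl chloride
Product: 21 2-(benzyloxy)-1-[4,6-bis(benzyloxy)-3-{(2R)-4-ArD-1-[2-(2-phenylethyl)-1,3-dioxolan-2-yl]butan-2-yl}-2-hydroxyphenyl]ethan-1-one, via bromomagnesium phenolate 20 (not isolated)
Conditions: EtMgBr (1.0 equiv), toluene/Et2O, 0 °C; 19, toluene, 0 °C → rt
Reagents that add atoms: none
Why: Metal-template ortho-acylation of a magnesium phenolate, a mild relative of the Fries and Friedel–Crafts acylations: in a weakly coordinating solvent the acyl chloride binds to the magnesium of 20 and is delivered to the only free ortho carbon through a six-membered chelate, and rearomatisation gives the chelated ortho-hydroxyaryl ketone. The other open ring position is para to the phenolate oxygen and flanked by two benzyloxy groups, and the chelate does not reach it.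

Step 12
Reactants: 21 2-(benzyloxy)-1-[4,6-bis(benzyloxy)-3-{(2R)-4-ArD-1-[2-(2-phenylethyl)-1,3-dioxolan-2-yl]butan-2-yl}-2-hydroxyphenyl]ethan-1-one; 22 benzoyl chloride
Product: 23 3,5-bis(benzyloxy)-2-[(benzyloxy)acetyl]-6-{(2R)-4-ArD-1-[2-(2-phenylethyl)-1,3-dioxolan-2-yl]butan-2-yl}phenyl benzoate
Conditions: Et3N, DMAP (cat.), CH2Cl2, 0 °C → rt
Reagents that add atoms: none
Why: O-Acylation of the hydrogen-bonded phenol under nucleophilic catalysis (esterification) installs the benzoyl group that becomes C2 and ring B.

Step 13
Reactants: 23 3,5-bis(benzyloxy)-2-[(benzyloxy)acetyl]-6-{(2R)-4-ArD-1-[2-(2-phenylethyl)-1,3-dioxolan-2-yl]butan-2-yl}phenyl benzoate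
Product: 25 3,5,7-tris(benzyloxy)-8-{(3R)-1-[4-(benzyloxy)-3-methoxyphenyl]-5-oxo-7-phenylheptan-3-yl}-2-phenyl-4H-chromen-4-one, via 1,3-diketone 24 (not isolated)
Conditions: LiN(SiMe3)2 (3 equiv), THF, −78 → 0 °C; then AcOH/THF/dilute aqueous HCl, 60 °C
Reagents that add atoms: water, O
Why: Baker–Venkataraman rearrangement: the lithium enolate of the alpha-benzyloxy ketone attacks the neighbouring benzoate and the acyl group moves from oxygen to carbon to give 24. Acid then closes the pyranone by attack of the phenol on the benzoyl carbonyl with loss of water (cyclodehydration) and hydrolyses the dioxolane, which is safe here because O7 is still benzylated and cannot add to the C3 ketone.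

Step 14
Reactants: 25 3,5,7-tris(benzyloxy)-8-{(3R)-1-[4-(benzyloxy)-3-methoxyphenyl]-5-oxo-7-phenylheptan-3-yl}-2-phenyl-4H-chromen-4-one
Product: 26 3,5,7-trihydroxy-8-[(3R)-1-(4-hydroxy-3-methoxyphenyl)-5-oxo-7-phenylheptan-3-yl]-2-phenyl-4H-chromen-4-one
Conditions: H2 (1 atm), Pd/C (10 %), THF/MeOH, rt
Reagents that add atoms: none
Why: Hydrogenolysis of the four benzyl ethers under neutral conditions; the aliphatic ketone, the chromone double bond and the methyl ether should not be reduced at one atmosphere, and C5 no longer has an adjacent double bond that could migrate.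

## Compound list

1 | 2,4,6-trihydroxybenzaldehyde | O=Cc1c(O)cc(O)cc1O | starting material
2 | 2,4-bis(benzyloxy)-6-hydroxybenzaldehyde | O=Cc1c(O)cc(OCc2ccccc2)cc1OCc1ccccc1 | intermediate
3 | 2,4-bis(benzyloxy)-6-{[2-(trimethylsilyl)ethoxy]methoxy}benzaldehyde | O=Cc1c(OCOCC[Si](C)(C)C)cc(OCc2ccccc2)cc1OCc1ccccc1 | intermediate
4 | dimethyl (2-oxo-4-phenylbutyl)phosphonate | COP(=O)(OC)CC(=O)CCc1ccccc1 | starting material
5 | (1E)-1-[2,4-bis(benzyloxy)-6-{[2-(trimethylsilyl)ethoxy]methoxy}phenyl]-5-phenylpent-1-en-3-one | O=C(CCc1ccccc1)/C=C/c1c(OCOCC[Si](C)(C)C)cc(OCc2ccccc2)cc1OCc1ccccc1 | intermediate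
6 | bis(pinacolato)diboron | CC1(C)OB(OC1(C)C)B1OC(C)(C)C(C)(C)O1 | starting material
7 | (1R)-1-[2,4-bis(benzyloxy)-6-{[2-(trimethylsilyl)ethoxy]methoxy}phenyl]-5-phenyl-1-(4,4,5,5-tetramethyl-1,3,2-dioxaborolan-2-yl)pentan-3-one | CC1(C)OB(OC1(C)C)[C@H](CC(=O)CCc1ccccc1)c1c(OCOCC[Si](C)(C)C)cc(OCc2ccccc2)cc1OCc1ccccc1 | intermediate
8 | 2-{(2R)-2-[2,4-bis(benzyloxy)-6-{[2-(trimethylsilyl)ethoxy]methoxy}phenyl]-2-(4,4,5,5-tetramethyl-1,3,2-dioxaborolan-2-yl)ethyl}-2-(2-phenylethyl)-1,3-dioxolane | CC1(C)OB(OC1(C)C)[C@H](CC1(CCc2ccccc2)OCCO1)c1c(OCOCC[Si](C)(C)C)cc(OCc2ccccc2)cc1OCc1ccccc1 | intermediate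
9 | 4-(benzyloxy)-3-methoxybenzaldehyde | COc1cc(C=O)ccc1OCc1ccccc1 | starting material
10 | malonic acid | OC(=O)CC(=O)O | starting material
11 | (2E)-3-[4-(benzyloxy)-3-methoxyphenyl]prop-2-enoic acid | COc1cc(/C=C/C(=O)O)ccc1OCc1ccccc1 | intermediate
12 | 1-(benzyloxy)-4-[(E)-2-bromoethenyl]-2-methoxybenzene | COc1cc(/C=C/Br)ccc1OCc1ccccc1 | intermediate
13 | (E)-2-[4-(benzyloxy)-3-methoxyphenyl]ethenyllithium | COc1cc(/C=C/[Li])ccc1OCc1ccccc1 | intermediate (not isolated)
14 | lithium pinacolato borate complex of 8 carrying the (E)-2-[4-(benzyloxy)-3-methoxyphenyl]ethenyl group on boron, C5 (R) | [Li+].COc1cc(/C=C/[B-]2(OC(C)(C)C(C)(C)O2)[C@H](CC2(CCc3ccccc3)OCCO2)c2c(OCOCC[Si](C)(C)C)cc(OCc3ccccc3)cc2OCc2ccccc2)ccc1OCc1ccccc1 | intermediate (not isolated)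
15 | 2-{2-[2,4-bis(benzyloxy)-6-{[2-(trimethylsilyl)ethoxy]methoxy}phenyl]-4-[4-(benzyloxy)-3-methoxyphenyl]-4-iodo-3-(4,4,5,5-tetramethyl-1,3,2-dioxaborolan-2-yl)butyl}-2-(2-phenylethyl)-1,3-dioxolane, C5 configuration retained, C6 and C7 the anti-addition pair as both diastereomers (left unspecified) | COc1cc(C(I)C(B2OC(C)(C)C(C)(C)O2)[C@H](CC2(CCc3ccccc3)OCCO2)c2c(OCOCC[Si](C)(C)C)cc(OCc3ccccc3)cc2OCc2ccccc2)ccc1OCc1ccccc1 | intermediate (not isolated)
16 | 2-{(2S,3Z)-2-[2,4-bis(benzyloxy)-6-{[2-(trimethylsilyl)ethoxy]methoxy}phenyl]-4-[4-(benzyloxy)-3-methoxyphenyl]but-3-en-1-yl}-2-(2-phenylethyl)-1,3-dioxolane | COc1cc(\C=C/[C@H](CC2(CCc3ccccc3)OCCO2)c2c(OCOCC[Si](C)(C)C)cc(OCc3ccccc3)cc2OCc2ccccc2)ccc1OCc1ccccc1 | intermediate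
17 | 2-{(2R)-2-[2,4-bis(benzyloxy)-6-{[2-(trimethylsilyl)ethoxy]methoxy}phenyl]-4-[4-(benzyloxy)-3-methoxyphenyl]butyl}-2-(2-phenylethyl)-1,3-dioxolane | COc1cc(CC[C@H](CC2(CCc3ccccc3)OCCO2)c2c(OCOCC[Si](C)(C)C)cc(OCc3ccccc3)cc2OCc2ccccc2)ccc1OCc1ccccc1 | intermediate
18 | 3,5-bis(benzyloxy)-2-{(2R)-4-[4-(benzyloxy)-3-methoxyphenyl]-1-[2-(2-phenylethyl)-1,3-dioxolan-2-yl]butan-2-yl}phenol | COc1cc(CC[C@H](CC2(CCc3ccccc3)OCCO2)c2c(O)cc(OCc3ccccc3)cc2OCc2ccccc2)ccc1OCc1ccccc1 | intermediate
19 | (benzyloxy)acetyl chloride | O=C(Cl)COCc1ccccc1 | starting material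
20 | bromomagnesium phenolate of 18 | COc1cc(CC[C@H](CC2(CCc3ccccc3)OCCO2)c2c(O[Mg]Br)cc(OCc3ccccc3)cc2OCc2ccccc2)ccc1OCc1ccccc1 | intermediate (not isolated)
21 | 2-(benzyloxy)-1-[4,6-bis(benzyloxy)-3-{(2R)-4-[4-(benzyloxy)-3-methoxyphenyl]-1-[2-(2-phenylethyl)-1,3-dioxolan-2-yl]butan-2-yl}-2-hydroxyphenyl]ethan-1-one | COc1cc(CC[C@H](CC2(CCc3ccccc3)OCCO2)c2c(O)c(C(=O)COCc3ccccc3)c(OCc3ccccc3)cc2OCc2ccccc2)ccc1OCc1ccccc1 | intermediate
22 | benzoyl chloride | O=C(Cl)c1ccccc1 | starting material
23 | 3,5-bis(benzyloxy)-2-[(benzyloxy)acetyl]-6-{(2R)-4-[4-(benzyloxy)-3-methoxyphenyl]-1-[2-(2-phenylethyl)-1,3-dioxolan-2-yl]butan-2-yl}phenyl benzoate | COc1cc(CC[C@H](CC2(CCc3ccccc3)OCCO2)c2c(OC(=O)c3ccccc3)c(C(=O)COCc3ccccc3)c(OCc3ccccc3)cc2OCc2ccccc2)ccc1OCc1ccccc1 | intermediate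
24 | 2-(benzyloxy)-1-[4,6-bis(benzyloxy)-3-{(2R)-4-[4-(benzyloxy)-3-methoxyphenyl]-1-[2-(2-phenylethyl)-1,3-dioxolan-2-yl]butan-2-yl}-2-hydroxyphenyl]-3-phenylpropane-1,3-dione (the carbon between the carbonyls is enolisable and left unspecified) | COc1cc(CC[C@H](CC2(CCc3ccccc3)OCCO2)c2c(O)c(C(=O)C(OCc3ccccc3)C(=O)c3ccccc3)c(OCc3ccccc3)cc2OCc2ccccc2)ccc1OCc1ccccc1 | intermediate (not isolated)
25 | 3,5,7-tris(benzyloxy)-8-{(3R)-1-[4-(benzyloxy)-3-methoxyphenyl]-5-oxo-7-phenylheptan-3-yl}-2-phenyl-4H-chromen-4-one | COc1cc(CC[C@H](CC(=O)CCc2ccccc2)c2c(OCc3ccccc3)cc(OCc3ccccc3)c3c(=O)c(OCc4ccccc4)c(-c4ccccc4)oc23)ccc1OCc1ccccc1 | intermediate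
26 | 3,5,7-trihydroxy-8-[(3R)-1-(4-hydroxy-3-methoxyphenyl)-5-oxo-7-phenylheptan-3-yl]-2-phenyl-4H-chromen-4-one | COc1cc(CC[C@H](CC(=O)CCc2ccccc2)c2c(O)cc(O)c3c(=O)c(O)c(-c4ccccc4)oc23)ccc1O | target

## Step count and least certain steps

Total: 14 steps. Longest linear sequence: 12 steps (steps 1–5 and 8–14, from 1 to 26); the ring D bromide 12 takes two further steps (6 and 7).

**Step 4 (key step).** The borylcupration may be slow or incomplete, because the beta carbon is shielded by two ortho oxygens and the enone is deactivated by electron donation from ring A. Enantioface selection may also be eroded, because the twisted aryl group does not sit in the ligand pocket as a flat cinnamoyl unit does. Fallback, from 5 back to 8: the carbonyl is protected first under the conditions of step 5, giving 2-{(E)-2-[2,4-bis(benzyloxy)-6-{[2-(trimethylsilyl)ethoxy]methoxy}phenyl]ethenyl}-2-(2-phenylethyl)-1,3-dioxolane F1. The C–B centre is then set by a copper hydride-catalysed Markovnikov hydroboration of this beta-substituted styrene with pinacolborane (CuCl, NaOtBu, the appropriate antipode of DTBM-SEGPHOS, toluene, rt). Hydrocupration places copper on the benzylic carbon, and exchange with the borane gives 8 directly. This removes every pathway that involves the carbonyl and moves the enantio-determining event to a different elementary step, but it does not lower the steric demand at C5.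

**Step 8.** Complex 14 may form incompletely at the crowded boron. Iodine may also attack the electron-rich benzylic C–B bond or ring A in place of the alkenyl group, which would cost material and configuration. Fallback, from 8 back to 17, without iodine and with the smallest possible carbon nucleophile: a Matteson homologation with chloromethyllithium (chloroiodomethane, n-BuLi, THF, −78 °C → rt) inserts C6 with retention and gives 2-{(2R)-2-[2,4-bis(benzyloxy)-6-{[2-(trimethylsilyl)ethoxy]methoxy}phenyl]-3-(4,4,5,5-tetramethyl-1,3,2-dioxaborolan-2-yl)propyl}-2-(2-phenylethyl)-1,3-dioxolane F2. A second homologation inserts C7 and gives 2-{(2R)-2-[2,4-bis(benzyloxy)-6-{[2-(trimethylsilyl)ethoxy]methoxy}phenyl]-4-(4,4,5,5-tetramethyl-1,3,2-dioxaborolan-2-yl)butyl}-2-(2-phenylethyl)-1,3-dioxolane F3. A Suzuki–Miyaura coupling of this primary boronate with catalogue 1-(benzyloxy)-4-bromo-2-methoxybenzene (Pd(OAc)2, RuPhos, K3PO4, toluene/H2O, 90 °C) then gives 17, so step 9 is also bypassed.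

**Step 9.** Hydrogen transfer to the hindered cis-alkene may be slow, leaving mixtures of 16 and 17 that are hard to separate. Fallback, from 8 back to 17, in which no internal alkene is ever formed: a Zweifel olefination of 8 with vinylmagnesium bromide (THF/DMSO; I2; NaOMe) gives 2-{(2S)-2-[2,4-bis(benzyloxy)-6-{[2-(trimethylsilyl)ethoxy]methoxy}phenyl]but-3-en-1-yl}-2-(2-phenylethyl)-1,3-dioxolane F4. Hydroboration of the terminal alkene with 9-borabicyclo[3.3.1]nonane gives 9-{(3R)-3-[2,4-bis(benzyloxy)-6-{[2-(trimethylsilyl)ethoxy]methoxy}phenyl]-4-[2-(2-phenylethyl)-1,3-dioxolan-2-yl]butyl}-9-borabicyclo[3.3.1]nonane F5, which is coupled in the same flask with 1-(benzyloxy)-4-bromo-2-methoxybenzene (Pd(dppf)Cl2, K3PO4, THF/DMF/H2O, 60 °C) to give 17.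

**Step 11.** Acylation may go to oxygen in place of carbon, giving the aryl ester. The benzyl ether next to the new ketone may also be lost through magnesium halide chelation. Fallback, from 18 back to 21, built on the ortho-specific magnesium-mediated formylation: MgCl2, Et3N and paraformaldehyde in MeCN at reflux give 4,6-bis(benzyloxy)-3-{(2R)-4-[4-(benzyloxy)-3-methoxyphenyl]-1-[2-(2-phenylethyl)-1,3-dioxolan-2-yl]butan-2-yl}-2-hydroxybenzaldehyde F6. Addition of (benzyloxymethyl)lithium, made by tin–lithium exchange from tributyl[(benzyloxy)methyl]stannane and n-BuLi (THF, −78 °C, excess to allow for the phenol), gives 2-(benzyloxy)-1-[4,6-bis(benzyloxy)-3-{(2R)-4-[4-(benzyloxy)-3-methoxyphenyl]-1-[2-(2-phenylethyl)-1,3-dioxolan-2-yl]butan-2-yl}-2-hydroxyphenyl]ethan-1-ol F7 as a mixture of carbinol epimers. Oxidation of the benzylic alcohol with MnO2 (CH2Cl2, rt) gives 21.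

## Further compounds

F1 | step 4 | 2-{(E)-2-[2,4-bis(benzyloxy)-6-{[2-(trimethylsilyl)ethoxy]methoxy}phenyl]ethenyl}-2-(2-phenylethyl)-1,3-dioxolane | O1CCOC1(CCc1ccccc1)/C=C/c1c(OCOCC[Si](C)(C)C)cc(OCc2ccccc2)cc1OCc1ccccc1
F2 | step 8 | 2-{(2R)-2-[2,4-bis(benzyloxy)-6-{[2-(trimethylsilyl)ethoxy]methoxy}phenyl]-3-(4,4,5,5-tetramethyl-1,3,2-dioxaborolan-2-yl)propyl}-2-(2-phenylethyl)-1,3-dioxolane | CC1(C)OB(OC1(C)C)C[C@H](CC1(CCc2ccccc2)OCCO1)c1c(OCOCC[Si](C)(C)C)cc(OCc2ccccc2)cc1OCc1ccccc1
F3 | step 8 | 2-{(2R)-2-[2,4-bis(benzyloxy)-6-{[2-(trimethylsilyl)ethoxy]methoxy}phenyl]-4-(4,4,5,5-tetramethyl-1,3,2-dioxaborolan-2-yl)butyl}-2-(2-phenylethyl)-1,3-dioxolane | CC1(C)OB(OC1(C)C)CC[C@H](CC1(CCc2ccccc2)OCCO1)c1c(OCOCC[Si](C)(C)C)cc(OCc2ccccc2)cc1OCc1ccccc1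
F4 | step 9 | 2-{(2S)-2-[2,4-bis(benzyloxy)-6-{[2-(trimethylsilyl)ethoxy]methoxy}phenyl]but-3-en-1-yl}-2-(2-phenylethyl)-1,3-dioxolane | C=C[C@H](CC1(CCc2ccccc2)OCCO1)c1c(OCOCC[Si](C)(C)C)cc(OCc2ccccc2)cc1OCc1ccccc1
F5 | step 9 | 9-{(3R)-3-[2,4-bis(benzyloxy)-6-{[2-(trimethylsilyl)ethoxy]methoxy}phenyl]-4-[2-(2-phenylethyl)-1,3-dioxolan-2-yl]butyl}-9-borabicyclo[3.3.1]nonane | C(C[C@H](CC1(CCc2ccccc2)OCCO1)c1c(OCOCC[Si](C)(C)C)cc(OCc2ccccc2)cc1OCc1ccccc1)B1C2CCCC1CCC2
F6 | step 11 | 4,6-bis(benzyloxy)-3-{(2R)-4-[4-(benzyloxy)-3-methoxyphenyl]-1-[2-(2-phenylethyl)-1,3-dioxolan-2-yl]butan-2-yl}-2-hydroxybenzaldehyde | COc1cc(CC[C@H](CC2(CCc3ccccc3)OCCO2)c2c(O)c(C=O)c(OCc3ccccc3)cc2OCc2ccccc2)ccc1OCc1ccccc1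
F7 | step 11 | 2-(benzyloxy)-1-[4,6-bis(benzyloxy)-3-{(2R)-4-[4-(benzyloxy)-3-methoxyphenyl]-1-[2-(2-phenylethyl)-1,3-dioxolan-2-yl]butan-2-yl}-2-hydroxyphenyl]ethan-1-ol (carbinol epimers) | COc1cc(CC[C@H](CC2(CCc3ccccc3)OCCO2)c2c(O)c(C(O)COCc3ccccc3)c(OCc3ccccc3)cc2OCc2ccccc2)ccc1OCc1ccccc1
A1 | alternative 1 | 5-(benzyloxy)-2-{(2R)-4-[4-(benzyloxy)-3-methoxyphenyl]-1-[2-(2-phenylethyl)-1,3-dioxolan-2-yl]butan-2-yl}-3-{[tri(propan-2-yl)silyl]oxy}phenol | COc1cc(CC[C@H](CC2(CCc3ccccc3)OCCO2)c2c(O[Si](C(C)C)(C(C)C)C(C)C)cc(OCc3ccccc3)cc2O)ccc1OCc1ccccc1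
A2 | alternative 1 | 3-(benzyloxy)cyclobut-2-en-1-one | O=C1C=C(OCc2ccccc2)C1
A3 | alternative 1 | {[(3R)-5-[4-(benzyloxy)-3-methoxyphenyl]-3-{[2-(2-phenylethyl)-1,3-dioxolan-2-yl]methyl}pent-1-yn-1-yl]oxy}tri(propan-2-yl)silane | COc1cc(CC[C@H](CC2(CCc3ccccc3)OCCO2)C#CO[Si](C(C)C)(C(C)C)C(C)C)ccc1OCc1ccccc1
A4 | alternative 2 | (4R)-4-[2,4-bis(benzyloxy)-6-(methoxymethoxy)phenyl]oxolan-2-one | O1C[C@H](CC1=O)c1c(OCOC)cc(OCc2ccccc2)cc1OCc1ccccc1
A5 | alternative 2 | 3-[2,4-bis(benzyloxy)-6-(methoxymethoxy)phenyl]cyclobutan-1-one | O=C1CC(C1)c1c(OCOC)cc(OCc2ccccc2)cc1OCc1ccccc1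
A6 | alternative 3 | (4R)-5,7-bis(benzyloxy)-4-{2-[4-(benzyloxy)-3-methoxyphenyl]ethyl}-3,4-dihydro-2H-chromen-2-one | COc1cc(CC[C@H](CC(=O)O2)c3c2cc(OCc2ccccc2)cc3OCc2ccccc2)ccc1OCc1ccccc1
A7 | alternative 3 | 5,7-bis(benzyloxy)-4-{2-[4-(benzyloxy)-3-methoxyphenyl]ethyl}-2H-chromen-2-one | COc1cc(CCc2cc(=O)oc3cc(OCc4ccccc4)cc(OCc4ccccc4)c23)ccc1OCc1ccccc1
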